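Ring B is disconnected at C2–C3 and C1–C10, a Diels–Alder reaction of citraconic anhydride with a ring A 2-silyloxydiene. The step exploits three features: the C2 acyl carbon and the C1 sec-butyl carbon are cis, as the anhydride carbonyls are; C2 is a methyl-bearing quaternary centre; and the C9 carbonyl is the enol ether carbon of the adduct. One operation closes ring B, forms two C–C bonds and sets C1, C2 and C3. The diene, made from (−)-quinic acid, is a 1-(1-silyloxyvinyl)cyclohexene whose cis C4 and C6 oxygens are bridged by a benzylidene acetal, which blocks the upper face and forces the anhydride to add from below.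

Key step: step 12

Remark on labels: atoms keep the numbering of the target decalin. Ring B = C1 (sec-butyl), C2 (quaternary), C3 and C8 (ring fusion), C9 (ring ketone), C10 (carbinol). Ring A = C3, C4 (methyl), C5, C6 (carbinol), C7, C8. "Upper" is the face of H3, H8, the C2 methyl and the C6 and C10 hydroxyls; "lower" is the face of the C2 acyl carbon, the sec-butyl group, the C4 methyl and the C6 CH2O group. Quinic acid C1, C2, C3, C4, C5, C6 become C6, C7, C8, C3, C4, C5.

Assumption: commercial (−)-quinic acid is the (1S,3R,4S,5R) isomer. Its C1 supplies C6 in the configuration of the target; the oxygen at C4 is inverted in step 8 so that it can be tied to the C6 oxygen.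

Remark on design: a lone allylic silyl ether at C4 would sit pseudo-equatorial and steer the dienophile poorly. The bridging acetal holds both oxygens axial on one face and is later removed by neutral hydrogenolysis, which the silyl enol ether survives. Compounds 9 and 28 are carried as mixtures at one centre that is removed later.

Step 1
Reactants: 1 (−)-quinic acid
Product: 2 quinide (γ-lactone between the carboxyl group and the lower-face C4 hydroxyl)
Conditions: TsOH·H2O (cat.), toluene–DMF, reflux, Dean–Stark
Reagents that add atoms: none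
Why: Acid-catalysed lactonisation is favoured because the carboxyl group and the C4 hydroxyl are cis-1,3 on the ring; no stereocentre is touched.

Step 2
Reactants: 2 quinide
Product: 4 hydroxy alkene lactone (C3=C8 double bond), via thionocarbonate 3 (not isolated)
Conditions: 1,1'-thiocarbonyldiimidazole, THF, 65 °C; then P(OMe)3, 110 °C
Reagents that add atoms: 1,1'-thiocarbonyldiimidazole, S=C(n1ccnc1)n1ccnc1 (its C=S group is present only in 3)
Why: Corey–Winter olefination: only the cis-vicinal C8/C3 diol can close the five-membered thionocarbonate, and its syn-fragmentation with the phosphite gives the ring alkene without touching C4 or C6.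

Step 3
Reactants: 4 hydroxy alkene lactone
Product: 5 ring A triol (C4–OH lower; C6–OH upper; C6–CH2OH lower)
Conditions: LiAlH4, THF, 0 → 25 °C
Reagents that add atoms: none
Why: Hydride reduction of a lactone to the diol; the allylic C–O bond and both stereocentres are retained.

Step 4
Reactants: 5 ring A triol
Product: 6 primary triisopropylsilyl ether
Conditions: i-Pr3SiCl, imidazole, DMF, 0 °C
Reagents that add atoms: chlorotriisopropylsilane, CC(C)[Si](Cl)(C(C)C)C(C)C
Why: Silyl ether formation with a bulky chlorosilane is selective for the primary hydroxyl over the secondary allylic and tertiary ones.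

Step 5
Reactants: 6 primary silyl ether
Product: 7 (S)-5-hydroxy-5-[(triisopropylsilyloxy)methyl]cyclohex-2-en-1-one (C4 ketone)
Conditions: MnO2, CH2Cl2, 25 °C
Reagents that add atoms: none
Why: MnO2 oxidises only the allylic secondary alcohol to the enone under neutral conditions; the tertiary alcohol is inert and C6 stays as the only stereocentre.

Step 6
Reactants: 7 enone; 8 (trimethylsilyl)acetylene
Product: 9 β-alkynyl ketone (silylethynyl group on C8; both C8 epimers)
Conditions: 8, n-BuLi, Et2O, −78 °C; Me2AlCl; then 7, Ni(acac)2 (5 mol %), i-Bu2AlH (5 mol %), Et2O, −5 °C; aq NH4Cl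
Reagents that add atoms: none
Why: Nickel-catalysed conjugate addition of a dialkylaluminium acetylide, a known 1,4-alkynylation of s-trans cyclic enones; the C8 centre forms unselectively and is removed in step 7, and excess alane covers the free hydroxyl.

Step 7
Reactants: 9 β-alkynyl ketone
Product: 10 enynone (C3=C8 restored, alkyne on C8)
Conditions: IBX, 4-methoxypyridine N-oxide, DMSO, 25 °C
Reagents that add atoms: none
Why: IBX dehydrogenation of a ketone to the enone at room temperature; only the C3–C8 side can be desaturated because C6 bears no hydrogen.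

Step 8
Reactants: 10 enynone
Product: 12 cis-diol enyne (C4–OH and C6–OH both upper; terminal alkyne), via silylalkyne diol 11 (not isolated)
Conditions: Et2BOMe, THF–MeOH, −78 °C; NaBH4; then K2CO3, MeOH, 25 °C
Reagents that add atoms: none
Why: Narasaka–Prasad 1,3-syn reduction: boron chelates the C6 hydroxyl and the C4 carbonyl on the upper face and hydride attacks from below, so the new C4 hydroxyl is cis to the C6 hydroxyl; basic methanol then removes the alkynyl silyl group.

Step 9
Reactants: 12 cis-diol enyne
Product: 13 methyl ketone diol (acetyl on C8, C8=C3)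
Conditions: Ph3PAuCl (2 mol %), AgOTf (2 mol %), H2O, 1,4-dioxane, 60 °C
Reagents that add atoms: water, O
Why: Gold-catalysed Markovnikov hydration of a terminal alkyne gives the methyl ketone, here conjugated with the ring alkene; the alkyne is trans to C4 across the double bond, so the hydroxyls cannot cyclise onto it.

Step 10
Reactants: 13 methyl ketone diol
Product: 14 bridged benzylidene acetal (2-phenyl-1,3-dioxane across C4–O and C6–O)
Conditions: PhCH(OMe)2, pyridinium p-toluenesulfonate (cat.), CH2Cl2, 4 Å sieves, 25 °C
Reagents that add atoms: benzaldehyde dimethyl acetal, COC(OC)c1ccccc1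
Why: Acid-catalysed transacetalisation: only the cis-1,3-diol can close the bridging dioxane, and the acetal carbon equilibrates to the isomer with phenyl equatorial, pointing away from ring A.

Step 11
Reactants: 14 bridged benzylidene acetal
Product: 15 ring A 2-silyloxydiene
Conditions: t-BuMe2SiOTf, Et3N, CH2Cl2, −78 → 0 °C
Reagents that add atoms: tert-butyldimethylsilyl trifluoromethanesulfonate, CC(C)(C)[Si](C)(C)OS(=O)(=O)C(F)(F)F
Why: Kinetic enol silylation of the methyl ketone at CH3 with a silyl triflate and amine base gives the cross-conjugated 2-silyloxydiene; no stereocentre changes.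

Step 12
Reactants: 15 ring A 2-silyloxydiene; 16 citraconic anhydride
Product: 17 endo adduct (ring B closed; cyclic anhydride on the lower face; C8=C9 silyl enol ether)
Conditions: 16 (3 equiv), BHT (cat.), toluene, 110 °C, sealed tube
Reagents that add atoms: none
Why: Normal-electron-demand [4+2] cycloaddition, concerted but asynchronous, with bond C10–C1 leading and bond C3–C2 following; the closest known type is the Diels–Alder reaction of 2-silyloxydienes with cyclic anhydrides. Ring B closes as a six-membered ring by suprafacial addition across the s-cis diene C10=C9–C8=C3. C1 and C2 keep the cis geometry of the anhydride, so the future sec-butyl and acyl carbons end up on the same face. C3 is set relative to them by the endo transition state (anhydride under the diene, its methyl exo), which places H3 trans to the C2 carbonyl. The absolute sense at C1, C2 and C3 follows from attack on the lower diene face, because the benzylidene bridge over C4–O and C6–O covers the upper face. The orientation of the partners is the selectivity the step needs, and the silyloxy group supplies it by making C10 the nucleophilic terminus, which pairs with the unsubstituted, less hindered anhydride carbon.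

Step 13
Reactants: 17 endo adduct; 18 ethylmagnesium bromide
Product: 20 keto ester (C1 propanoyl; C2 CO2Me), via keto acid 19 (not isolated)
Conditions: 18 (1.1 equiv), THF, −78 °C; aq NaH2PO4; then Me3SiCHN2, toluene–MeOH, 0 °C
Reagents that add atoms: (trimethylsilyl)diazomethane, C[Si](C)(C)C=[N+]=[N-] (supplies the ester CH3 carbon)
Why: Grignard addition to a cyclic anhydride stops at the keto carboxylate and occurs at the carbonyl on tertiary C1, not at the neopentyl carbonyl on quaternary C2; the acid is then methylated with the diazo reagent, and C1 does not epimerise at −78 °C.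

Step 14
Reactants: 20 keto ester
Product: 21 diol (C4–OH and C6–OH free)
Conditions: H2 (1 atm), Pd(OH)2/C, EtOAc, 25 °C
Reagents that add atoms: none
Why: Hydrogenolysis of a benzylidene acetal frees both hydroxyls under neutral conditions that leave the tetrasubstituted silyl enol ether, the ketone and the ester intact.

Step 15
Reactants: 21 diol
Product: 22 C4 ketone
Conditions: Dess–Martin periodinane, NaHCO3, CH2Cl2, 0 °C
Reagents that add atoms: none
Why: Dess–Martin oxidation of the secondary C4 alcohol; the tertiary C6 alcohol is inert, and buffered, base-free conditions protect the acidic C3–H and C1–H positions.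

Step 16
Reactants: 22 C4 ketone
Product: 23 bis-alkene (C4=CH2 and C1–C(=CH2)CH2CH3)
Conditions: Zn, CH2Br2, TiCl4, THF–CH2Cl2, 0 → 25 °C
Reagents that add atoms: dibromomethane, BrCBr
Why: Takai–Lombardo methylenation converts both ketones into 1,1-disubstituted alkenes with a non-basic zinc–titanium methylene reagent that does not enolise C1–H or C3–H and leaves the ester alone.

Step 17
Reactants: 23 bis-alkene
Product: 24 saturated ester (C4 methyl lower; C1 (R)-sec-butyl)
Conditions: H2 (3 atm), RhCl(PPh3)3 (10 mol %), benzene–EtOH, 25 °C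
Reagents that add atoms: none
Why: Homogeneous hydrogenation with RhCl(PPh3)3 reduces 1,1-disubstituted alkenes without double-bond migration and spares the tetrasubstituted enol ether; at C4 hydrogen should enter from the upper face because the lower face is screened by C2 with its ester and by the CH2OSi group on C6, and at the side chain the ethyl group eclipses H1 so that hydrogen adds to the alkene face turned toward C10, away from quaternary C2, which gives the R centre.

Step 18
Reactants: 24 saturated ester
Product: 25 primary alcohol (C2–CH2OH)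
Conditions: LiAlH4, THF, 0 → 40 °C
Reagents that add atoms: none
Why: LiAlH4 reduction of the hindered methyl ester to the neopentyl alcohol; the enol ether and the silyl ether are stable to hydride.

Step 19
Reactants: 25 primary alcohol
Product: 26 aldehyde (C2–CHO)
Conditions: Dess–Martin periodinane, NaHCO3, CH2Cl2, 0 °C
Reagents that add atoms: none
Why: Dess–Martin oxidation of the primary alcohol; the aldehyde sits on quaternary C2 and cannot epimerise, and the tertiary alcohol is inert.

Step 20
Reactants: 26 aldehyde; 27 vinylmagnesium bromide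
Product: 28 allylic alcohol (C2–CH(OH)CH=CH2; both carbinol epimers)
Conditions: 27 (4 equiv), THF, −78 → −20 °C; aq NH4Cl
Reagents that add atoms: none
Why: Grignard 1,2-addition to the aldehyde; the new carbinol centre forms as a mixture that is erased by oxidation in step 24, and excess reagent covers the free C6 hydroxyl.

Step 21
Reactants: 28 allylic alcohol
Product: 29 cis-fused C9 ketone (H8 upper)
Conditions: Bu4NF, AcOH, THF, 0 °C
Reagents that add atoms: none
Why: Fluoride cleaves the silyl enol ether much faster than the primary alkyl silyl ether, and the enolate is protonated by acetic acid at C8 from the upper face, opposite the lower-face groups on C2 and C4, which should give the cis ring fusion.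

Step 22
Reactants: 29 cis-fused C9 ketone
Product: 32 α-methylene ketone (C10=CH2), via Mannich base 30 (not isolated), via methiodide 31 (not isolated)
Conditions: LDA (3.5 equiv), THF, −78 °C; Me2N=CH2+ I−; then MeI, CH2Cl2; aq NaHCO3, 25 °C
Reagents that add atoms: N,N-dimethylmethyleneiminium iodide, C=[N+](C)C.[I-] (supplies the C10 methylene carbon; its NMe2 group is present only in 30 and 31); iodomethane, CI (N-methyl group of 31 only)
Why: Kinetic deprotonation at the C10 methylene and not the C8 methine, Mannich reaction with Eschenmoser's salt, N-methylation and E1cB elimination give the α-methylene ketone; the two alkoxides formed first are spectators.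

Step 23
Reactants: 32 α-methylene ketone
Product: 34 ketol (C10 OH upper; C10 CH3 lower), via hydroperoxide 33 (not isolated)
Conditions: Mn(dpm)3 (10 mol %; dpm = dipivaloylmethanate), PhSiH3, O2 (1 atm), i-PrOH–CH2Cl2, 0 °C; then P(OEt)3
Reagents that add atoms: dioxygen, O=O
Why: Mukaiyama hydration of an enone: hydrogen-atom transfer from a manganese hydride to the CH2 terminus gives the tertiary α-keto radical at C10, which should take up O2 from the upper face, away from the sec-butyl group on C1 and the lower-face C2 side chain, and the phosphite reduces the hydroperoxide; the isolated vinyl group is much less reactive under these conditions.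

Step 24
Reactants: 34 ketol
Product: 35 vinyl ketone (C2–C(=O)CH=CH2)
Conditions: Dess–Martin periodinane, NaHCO3, CH2Cl2, 0 °C
Reagents that add atoms: none
Why: Dess–Martin oxidation converts both epimers of the allylic alcohol into one vinyl ketone; the tertiary alcohols are inert.

Step 25
Reactants: 35 vinyl ketone
Product: 37 β-hydroxy ketone silyl ether, via boronate 36 (not isolated)
Conditions: CuCl (5 mol %), DPEphos (5 mol %), NaOt-Bu (10 mol %), B2pin2, MeOH, THF, 25 °C; then H2O2, pH 7 buffer, 0 °C
Reagents that add atoms: bis(pinacolato)diboron, CC1(C)OB(OC1(C)C)B1OC(C)(C)C(C)(C)O1 (Bpin group of 36 only); hydrogen peroxide, OO (hydroxyl oxygen)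
Why: Copper-catalysed conjugate borylation of the enone followed by oxidation of the C–B bond gives the β-hydroxy ketone; the hindered ring ketone does not react.

Step 26
Reactants: 37 β-hydroxy ketone silyl ether
Product: 38 target CNP0112523.4
Conditions: HF·pyridine, pyridine, THF, 0 → 25 °C
Reagents that add atoms: none
Why: Fluoride-mediated desilylation under buffered, mildly acidic conditions removes the last silyl ether without retro-aldol cleavage or dehydration of the β-hydroxy ketone.

Compound list

1 | (−)-quinic acid, (1S,3R,4S,5R)-1,3,4,5-tetrahydroxycyclohexane-1-carboxylic acid | O[C@@]1(C(=O)O)C[C@@H](O)[C@@H](O)[C@H](O)C1 | starting material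
2 | quinide: γ-lactone of 1 between the carboxyl group and the C4 hydroxyl, lactone bridge lower, hydroxyls at C6, C8 and C3 upper | O[C@@]1(C(=O)O2)C[C@@H](O)[C@@H](O)[C@H]2C1 | intermediate
3 | quinide cyclic thionocarbonate across C8–O and C3–O | O[C@@]1(C(=O)O2)C[C@H]3OC(=S)O[C@H]3[C@H]2C1 | intermediate (not isolated)
4 | 1-hydroxy-6-oxabicyclo[3.2.1]oct-3-en-7-one: quinide with a C3=C8 double bond in place of the two hydroxyls, C6–OH upper | O[C@@]1(C(=O)O2)CC=C[C@H]2C1 | intermediate
5 | 5-(hydroxymethyl)cyclohex-2-ene-1,5-diol: C3=C8 alkene, C4–OH lower, C6–OH upper, C6–CH2OH lower | O[C@@]1(CO)CC=C[C@H](O)C1 | intermediate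
6 | primary triisopropylsilyl ether of 5 | O[C@@]1(CO[Si](C(C)C)(C(C)C)C(C)C)CC=C[C@H](O)C1 | intermediate
7 | (S)-5-hydroxy-5-[(triisopropylsilyloxy)methyl]cyclohex-2-en-1-one: C4 ketone, C3=C8, C6–OH upper | O[C@@]1(CO[Si](C(C)C)(C(C)C)C(C)C)CC=CC(=O)C1 | intermediate
8 | (trimethylsilyl)acetylene | C#C[Si](C)(C)C | starting material
9 | 5-hydroxy-5-[(triisopropylsilyloxy)methyl]-3-[(trimethylsilyl)ethynyl]cyclohexan-1-one, C6 as in 7, both epimers at C8 | O[C@@]1(CO[Si](C(C)C)(C(C)C)C(C)C)CC(C#C[Si](C)(C)C)CC(=O)C1 | intermediate
10 | 5-hydroxy-5-[(triisopropylsilyloxy)methyl]-3-[(trimethylsilyl)ethynyl]cyclohex-2-en-1-one, C6 as in 7 | O[C@@]1(CO[Si](C(C)C)(C(C)C)C(C)C)CC(C#C[Si](C)(C)C)=CC(=O)C1 | intermediate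
11 | cis-diol from 10: C4–OH and C6–OH both upper, alkyne still silylated | O[C@@]1(CO[Si](C(C)C)(C(C)C)C(C)C)CC(C#C[Si](C)(C)C)=C[C@@H](O)C1 | intermediate (not isolated)
12 | 3-ethynyl-5-[(triisopropylsilyloxy)methyl]cyclohex-2-ene-1,5-diol, C4–OH and C6–OH both upper | O[C@@]1(CO[Si](C(C)C)(C(C)C)C(C)C)CC(C#C)=C[C@@H](O)C1 | intermediate
13 | methyl ketone: acetyl on C8 of the C8=C3 cyclohexene, C4–OH and C6–OH upper, C6–CH2OSi(i-Pr)3 lower | O[C@@]1(CO[Si](C(C)C)(C(C)C)C(C)C)CC(C(C)=O)=C[C@@H](O)C1 | intermediate
14 | benzylidene acetal of 13: 2-phenyl-1,3-dioxane bridging C4–O and C6–O on the upper face, phenyl equatorial | CC(=O)C1=C[C@@H]2C[C@](CO[Si](C(C)C)(C(C)C)C(C)C)(C1)O[C@@H](c1ccccc1)O2 | intermediate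
15 | ring A 2-silyloxydiene: 14 with the acetyl group converted into CH2=C(OSiMe2t-Bu)– on C8 | C=C(O[Si](C)(C)C(C)(C)C)C1=C[C@@H]2C[C@](CO[Si](C(C)C)(C(C)C)C(C)C)(C1)O[C@@H](c1ccccc1)O2 | intermediate (key-step precursor)
16 | citraconic anhydride (methylmaleic anhydride) | CC1=CC(=O)OC1=O | starting material
17 | endo adduct: ring B with the cyclic anhydride at C1 and C2 on the lower face, C2 methyl upper, H3 upper, C8=C9 tert-butyldimethylsilyl enol ether, ring A bridge and CH2OSi(i-Pr)3 as in 15 | O=C1OC(=O)[C@]2(C)[C@@H]3[C@@H]4C[C@](CO[Si](C(C)C)(C(C)C)C(C)C)(CC3=C(O[Si](C)(C)C(C)(C)C)C[C@H]12)O[C@@H](c1ccccc1)O4 | intermediate (key-step product)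
18 | ethylmagnesium bromide | CC[Mg]Br | starting material
19 | keto acid: C1 propanoyl (lower), C2 CO2H (lower), rest as 17; may exist as the cyclic lactol | CCC(=O)[C@@H]1[C@](C)(C(=O)O)[C@@H]2[C@@H]3C[C@](O[C@@H](c4ccccc4)O3)(CO[Si](C(C)C)(C(C)C)C(C)C)CC2=C(O[Si](C)(C)C(C)(C)C)C1 | intermediate (not isolated)
20 | methyl ester of 19 | CCC(=O)[C@@H]1[C@](C)(C(=O)OC)[C@@H]2[C@@H]3C[C@](O[C@@H](c4ccccc4)O3)(CO[Si](C(C)C)(C(C)C)C(C)C)CC2=C(O[Si](C)(C)C(C)(C)C)C1 | intermediate
21 | diol: 20 without the benzylidene group, C4–OH and C6–OH upper | CCC(=O)[C@@H]1[C@](C)(C(=O)OC)[C@@H]2[C@@H](O)C[C@](O)(CO[Si](C(C)C)(C(C)C)C(C)C)CC2=C(O[Si](C)(C)C(C)(C)C)C1 | intermediate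
22 | C4 ketone of 21 | CCC(=O)[C@@H]1[C@](C)(C(=O)OC)[C@@H]2C(=O)C[C@](O)(CO[Si](C(C)C)(C(C)C)C(C)C)CC2=C(O[Si](C)(C)C(C)(C)C)C1 | intermediate
23 | bis-alkene: C4=CH2 and but-1-en-2-yl on C1 | CCC(=C)[C@@H]1[C@](C)(C(=O)OC)[C@@H]2C(=C)C[C@](O)(CO[Si](C(C)C)(C(C)C)C(C)C)CC2=C(O[Si](C)(C)C(C)(C)C)C1 | intermediate
24 | saturated ester: C4 methyl lower, C1 (R)-sec-butyl lower, C2 CO2Me, C6–OH upper, C8=C9 silyl enol ether | CC[C@@H](C)[C@@H]1[C@](C)(C(=O)OC)[C@@H]2[C@H](C)C[C@](O)(CO[Si](C(C)C)(C(C)C)C(C)C)CC2=C(O[Si](C)(C)C(C)(C)C)C1 | intermediate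
25 | primary alcohol: C2–CH2OH, rest as 24 | CC[C@@H](C)[C@@H]1[C@](C)(CO)[C@@H]2[C@H](C)C[C@](O)(CO[Si](C(C)C)(C(C)C)C(C)C)CC2=C(O[Si](C)(C)C(C)(C)C)C1 | intermediate
26 | aldehyde: C2–CHO, rest as 24 | CC[C@@H](C)[C@@H]1[C@](C)(C=O)[C@@H]2[C@H](C)C[C@](O)(CO[Si](C(C)C)(C(C)C)C(C)C)CC2=C(O[Si](C)(C)C(C)(C)C)C1 | intermediate
27 | vinylmagnesium bromide | C=C[Mg]Br | starting material
28 | allylic alcohol: C2–CH(OH)CH=CH2, both carbinol epimers | CC[C@@H](C)[C@@H]1[C@](C)(C(O)C=C)[C@@H]2[C@H](C)C[C@](O)(CO[Si](C(C)C)(C(C)C)C(C)C)CC2=C(O[Si](C)(C)C(C)(C)C)C1 | intermediate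
29 | cis-fused C9 ketone: H8 upper, C10 H2 | CC[C@@H](C)[C@@H]1[C@](C)(C(O)C=C)[C@@H]2[C@H](C)C[C@](O)(CO[Si](C(C)C)(C(C)C)C(C)C)C[C@@H]2C(=O)C1 | intermediate
30 | Mannich base: C10–CH2NMe2 | CC[C@@H](C)[C@@H]1[C@](C)(C(O)C=C)[C@@H]2[C@H](C)C[C@](O)(CO[Si](C(C)C)(C(C)C)C(C)C)C[C@@H]2C(=O)C1CN(C)C | intermediate (not isolated)
31 | methiodide of 30 | CC[C@@H](C)[C@@H]1[C@](C)(C(O)C=C)[C@@H]2[C@H](C)C[C@](O)(CO[Si](C(C)C)(C(C)C)C(C)C)C[C@@H]2C(=O)C1C[N+](C)(C)C.[I-] | intermediate (not isolated)
32 | α-methylene ketone: C10=CH2 | CC[C@@H](C)[C@@H]1[C@](C)(C(O)C=C)[C@@H]2[C@H](C)C[C@](O)(CO[Si](C(C)C)(C(C)C)C(C)C)C[C@@H]2C(=O)C1=C | intermediate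
33 | C10 hydroperoxide: OOH upper, CH3 lower | CC[C@@H](C)[C@@H]1[C@](C)(C(O)C=C)[C@@H]2[C@H](C)C[C@](O)(CO[Si](C(C)C)(C(C)C)C(C)C)C[C@@H]2C(=O)[C@@]1(C)OO | intermediate (not isolated)
34 | ketol: C10 OH upper, C10 CH3 lower | CC[C@@H](C)[C@@H]1[C@](C)(C(O)C=C)[C@@H]2[C@H](C)C[C@](O)(CO[Si](C(C)C)(C(C)C)C(C)C)C[C@@H]2C(=O)[C@@]1(C)O | intermediate
35 | vinyl ketone: C2–C(=O)CH=CH2 | CC[C@@H](C)[C@@H]1[C@](C)(C(=O)C=C)[C@@H]2[C@H](C)C[C@](O)(CO[Si](C(C)C)(C(C)C)C(C)C)C[C@@H]2C(=O)[C@@]1(C)O | intermediate
36 | β-boryl ketone: C2–C(=O)CH2CH2Bpin | CC[C@@H](C)[C@@H]1[C@](C)(C(=O)CCB3OC(C)(C)C(C)(C)O3)[C@@H]2[C@H](C)C[C@](O)(CO[Si](C(C)C)(C(C)C)C(C)C)C[C@@H]2C(=O)[C@@]1(C)O | intermediate (not isolated)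
37 | triisopropylsilyl ether of the target at the C6 CH2OH group | CC[C@@H](C)[C@@H]1[C@](C)(C(=O)CCO)[C@@H]2[C@H](C)C[C@](O)(CO[Si](C(C)C)(C(C)C)C(C)C)C[C@@H]2C(=O)[C@@]1(C)O | intermediate
38 | CNP0112523.4: cis-fused decalin-9-one with C1 (R)-sec-butyl lower, C2 methyl upper and 3-hydroxypropanoyl lower, H3 and H8 upper, C4 methyl lower, C6 OH upper and CH2OH lower, C10 OH upper and methyl lower | CC[C@@H](C)[C@@H]1[C@](C)(C(=O)CCO)[C@@H]2[C@H](C)C[C@](O)(CO)C[C@@H]2C(=O)[C@@]1(C)O | target

Total step count: 26. Longest linear sequence: 26 steps, from 1 to 38; compounds 8, 16, 18 and 27 enter as single building blocks.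

Steps most likely to fail

Step 12. Bond formation between the methyl-bearing anhydride carbon and the hindered C3 terminus may be slow, so that thermal isomerisation or loss of the silyl group from diene 15 competes; endo control and the orientation of the partners may also be incomplete. The fallback leaves the thermal pericyclic mode and runs the annulation as a polar two-stage process from 15 and 16 back to 17. Tf2NH (5 mol %) in CH2Cl2 at −78 °C generates t-BuMe2SiNTf2, which silylates the anhydride. Mukaiyama–Michael addition of C10 to the unsubstituted carbon is followed by ring closure of the silyl ketene acetal at C3, and silyl transfer returns the enol ether. No new compound is formed (F0).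

Step 17. Facial discrimination at the freely rotating 1,1-disubstituted alkene on C1 may be poor, giving both epimers at the sec-butyl carbon; delivery to the wrong face at C4 is less likely. The fallback separates the two reductions and replaces substrate control by directed and catalyst control. From 23, [Ir(cod)(PCy3)(py)]PF6 (2 mol %), H2 (1 atm), CH2Cl2, 0 °C, stopped after one equivalent, delivers hydrogen to the C4 alkene from the side of the C6 hydroxyl and should give the mono-alkene ester with the C4 methyl in place, F1. The remaining alkene is then reduced with a chiral iridium phosphino-oxazoline catalyst, [Ir(cod)((S)-t-Bu-PHOX)][B(3,5-(CF3)2C6H3)4] or its enantiomer, whichever is matched with the substrate, under H2 (50 bar) in CH2Cl2, which returns to 24.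

Step 16. The titanium Lewis acid may enolise the C4 ketone toward the doubly activated C3–H, with loss of the ring-fusion configuration, or open the C4 ketone/C6 hydroxyl pair by retro-aldol cleavage; the hindered ethyl ketone may also react incompletely. The fallback is a two-stage Peterson olefination from 22. Me3SiCH2Li and CeCl3 in THF at −78 °C add to both ketones without enolisation and should give the bis(β-hydroxysilane), F2. KH in THF at 0 °C then effects syn-elimination at both sites, which returns to 23.

Further compounds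

F0 | step 12 | none | none
F1 | step 17 | mono-alkene ester: C4 methyl lower, but-1-en-2-yl still on C1, rest as 23 | CCC(=C)[C@@H]1[C@](C)(C(=O)OC)[C@@H]2[C@H](C)C[C@](O)(CO[Si](C(C)C)(C(C)C)C(C)C)CC2=C(O[Si](C)(C)C(C)(C)C)C1
F2 | step 16 | bis(β-hydroxysilane): Me3SiCH2 and OH on C4 and on the former ethyl ketone carbon, new carbinol centres as mixtures | CCC(O)(C[Si](C)(C)C)[C@@H]1[C@](C)(C(=O)OC)[C@@H]2C(O)(C[Si](C)(C)C)C[C@](O)(CO[Si](C(C)C)(C(C)C)C(C)C)CC2=C(O[Si](C)(C)C(C)(C)C)C1
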